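**Plan**
1. Retrosynthesis: remove the acetyl helper on O7; cut the O–C(CH3)2 bond of ring D (the dimethyldihydropyran fused to ring B), then the C3'–CH2 bond, which leads back to a 1,1-dimethylallyl ether on O4'; cut C2–C1' (chromone plus arylboronic acid); cut C8–CH2 back to a 1,1-dimethylallyl ether on O7.
2. Forward: both C5 units are put on oxygen by the same two operations (O-alkylation with 3-chloro-3-methylbut-1-yne, semihydrogenation). The ring A unit is moved from O7 to C8 on the chromone and O7 is capped as acetate. The fragments are joined at C2–C1', giving ring C its saturated form. The ring B unit is then moved from O4' to C3' and closed to ring D, the last ring, and the acetate is removed.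
3. Enabling feature: each C5 unit sits on the carbon ortho to a phenolic oxygen (C8 beside O7 in ring A, C3' beside O4' in ring B). An O-bound 1,1-dimethylallyl group is therefore a latent ortho-prenyl group, and on ring B the freed O4'–H lies six atoms from C(CH3)2. Ring A stays open because O7 is an acetate.
4. Stereochemistry: the single stereocentre C2 (S) comes from the chiral bisphosphine on rhodium in the conjugate addition; all later steps are base-free or near neutral.

Key step: step 8

Assumption: the (S)-configured biaryl bisphosphine on rhodium is taken to deliver the aryl group to the chromone face that gives (2S), by analogy with (S)-BINAP/rhodium giving (S)-3-arylcyclohexanones from 2-cyclohexenone; should the sense be opposite, the (R)-ligand is used.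

**Route**

Step 1
Reactants: 1 7-hydroxy-4H-chromen-4-one; 2 3-chloro-3-methylbut-1-yne
Product: 3 7-[(2-methylbut-3-yn-2-yl)oxy]-4H-chromen-4-one
Conditions: K2CO3, KI, CuI (cat.), acetone, reflux
Reagents that add atoms: none
Why: Copper-assisted Williamson-type O-alkylation of the phenoxide of 1 (its only acidic O–H, the chromone ring being inert to carbonate in acetone) with the tertiary propargylic chloride should give the hindered 1,1-dimethylpropargyl ether, a reaction type that is standard for phenols.

Step 2
Reactants: 3 7-[(2-methylbut-3-yn-2-yl)oxy]-4H-chromen-4-one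
Product: 4 7-[(2-methylbut-3-en-2-yl)oxy]-4H-chromen-4-one
Conditions: H2 (1 atm), Pd/CaCO3 poisoned with Pb(OAc)2 (Lindlar catalyst), quinoline, EtOAc, 23 °C
Reagents that add atoms: none
Why: Lindlar semihydrogenation should stop at the vinyl group because the lead- and quinoline-poisoned palladium surface reduces the terminal alkyne much faster than the resulting alkene or the vinylogous-ester C2=C3 bond of the chromone.

Step 3
Reactants: 4 7-[(2-methylbut-3-en-2-yl)oxy]-4H-chromen-4-one
Product: 6 8-(3-methylbut-2-en-1-yl)-4-oxo-4H-chromen-7-yl acetate, via 7-hydroxy-8-prenylchromone 5 (not isolated)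
Conditions: Ac2O, PhNEt2, 150 °C
Reagents that add atoms: acetic anhydride, CC(=O)OC(C)=O
Why: Aromatic Claisen rearrangement ([3,3]-sigmatropic shift through a chair transition state) should move the C5 unit from O7 to C8 rather than C6 because the C7–C8 bond of the benzopyranone has the higher double-bond character, the allylic inversion turning the 1,1-dimethylallyl group into the 3-methylbut-2-enyl group, and acetic anhydride acetylates the freed 7-OH of 5 in the same flask so that this phenol is masked for steps 7 and 8.

Step 4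
Reactants: 7 4-bromophenol; 2 3-chloro-3-methylbut-1-yne
Product: 8 1-bromo-4-[(2-methylbut-3-yn-2-yl)oxy]benzene
Conditions: K2CO3, KI, CuI (cat.), acetone, reflux
Reagents that add atoms: none
Why: The same copper-assisted Williamson-type O-alkylation as in step 1 should etherify the phenoxide of 4-bromophenol with the tertiary propargylic chloride without touching the aryl bromide.

Step 5
Reactants: 8 1-bromo-4-[(2-methylbut-3-yn-2-yl)oxy]benzene
Product: 9 1-bromo-4-[(2-methylbut-3-en-2-yl)oxy]benzene
Conditions: H2 (1 atm), Pd/CaCO3 poisoned with Pb(OAc)2 (Lindlar catalyst), quinoline, EtOAc, 23 °C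
Reagents that add atoms: none
Why: Lindlar semihydrogenation as in step 2 should reduce only the terminal alkyne, since the poisoned catalyst neither hydrogenolyses the aryl bromide nor readily reduces the hindered vinyl group.

Step 6
Reactants: 9 1-bromo-4-[(2-methylbut-3-en-2-yl)oxy]benzene
Product: 12 {4-[(2-methylbut-3-en-2-yl)oxy]phenyl}boronic acid, via aryllithium 10 (not isolated), via lithium aryltriisopropoxyborate 11 (not isolated)
Conditions: n-BuLi, THF, −78 °C; B(OiPr)3, −78 °C to 23 °C; aq. NH4Cl
Reagents that add atoms: triisopropyl borate, CC(C)OB(OC(C)C)OC(C)C; water, O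
Why: Bromine–lithium exchange at −78 °C and trapping of aryllithium 10 with triisopropyl borate (lithiation–borylation) should give borate 11, which the weakly acidic aqueous quench hydrolyses to the boronic acid while the acid-sensitive tertiary allyl ether survives.

Step 7
Reactants: 6 8-(3-methylbut-2-en-1-yl)-4-oxo-4H-chromen-7-yl acetate; 12 {4-[(2-methylbut-3-en-2-yl)oxy]phenyl}boronic acid
Product: 13 (2S)-2-{4-[(2-methylbut-3-en-2-yl)oxy]phenyl}-8-(3-methylbut-2-en-1-yl)-4-oxo-3,4-dihydro-2H-chromen-7-yl acetate
Conditions: [Rh(OH)(cod)]2 (1.5 mol %), (S)-6,6'-dimethoxy-2,2'-bis[bis(3,4,5-trifluorophenyl)phosphino]-1,1'-biphenyl (3.3 mol %), 12 (2 equiv), PhMe/H2O (10:1), 30 °C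
Reagents that add atoms: none
Why: In this Hayashi–Miyaura reaction (rhodium-catalysed asymmetric 1,4-addition of an arylboronic acid to a chromone) the aryl–rhodium species bearing the (S)-bisphosphine should insert the C2=C3 bond from one enantiotopic face and the resulting rhodium enolate is protonated by water, which sets C2 as (S) under base-free conditions that spare the aryl acetate, both alkenes, the tertiary allyl ether and the configurationally labile flavanone.

Step 8
Reactants: 13 (2S)-2-{4-[(2-methylbut-3-en-2-yl)oxy]phenyl}-8-(3-methylbut-2-en-1-yl)-4-oxo-3,4-dihydro-2H-chromen-7-yl acetate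
Product: 15 (2S)-2-(2,2-dimethyl-3,4-dihydro-2H-chromen-6-yl)-8-(3-methylbut-2-en-1-yl)-4-oxo-3,4-dihydro-2H-chromen-7-yl acetate, via o-prenylphenol 14 (not isolated)
Conditions: PhMe, 110 °C; then 23 °C, AgOTf (5 mol %)
Reagents that add atoms: none
Why: On heating, the aryl 1,1-dimethylallyl ether on O4' undergoes a concerted [3,3]-sigmatropic (aromatic Claisen) shift through a chair transition state to C3' (C5' is equivalent and C1' is blocked), and rearomatisation unveils o-prenylphenol 14. AgOTf, together with the trace of triflic acid it releases, then activates the ring B prenyl alkene in the Markovnikov sense and O4' attacks the developing tertiary carbon, which forms the O–C(CH3)2 bond. The closest known reaction types are the thermal Claisen rearrangement of aryl 1,1-dimethylallyl ethers and the silver- or acid-catalysed cycloisomerisation of o-prenylphenols to 2,2-dimethylchromans. Ring D closes in a 6-endo-trig mode. No stereocentre is formed, and C2 (S) should be preserved because the sequence is free of base and only briefly weakly acidic. The selectivity needed is between the two prenyl groups, and the substrate secures it: O7 is an acetate, so the 8-prenyl group of ring A has no O–H partner and any cation formed there can only revert to the alkene.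

Step 9
Reactants: 15 (2S)-2-(2,2-dimethyl-3,4-dihydro-2H-chromen-6-yl)-8-(3-methylbut-2-en-1-yl)-4-oxo-3,4-dihydro-2H-chromen-7-yl acetate
Product: 16 Euchrenone a17, (2S)-2-(2,2-dimethyl-3,4-dihydro-2H-chromen-6-yl)-7-hydroxy-8-(3-methylbut-2-en-1-yl)-2,3-dihydro-4H-chromen-4-one
Conditions: NH4OAc, MeOH/H2O (4:1), 23 °C
Reagents that add atoms: none
Why: Near-neutral methanolysis of the aryl acetate, which is activated by the para carbonyl group (ester cleavage by transesterification), should free the 7-OH without a base strong enough to open ring C by retro-oxa-Michael reaction, so C2 stays (S) and the neighbouring 8-prenyl group is not exposed to acid.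

**Compound list**
1 | 7-hydroxy-4H-chromen-4-one (7-hydroxychromone) | O=c1ccoc2cc(O)ccc12 | starting material
2 | 3-chloro-3-methylbut-1-yne | C#CC(C)(C)Cl | starting material
3 | 7-[(2-methylbut-3-yn-2-yl)oxy]-4H-chromen-4-one | O=c1ccoc2cc(OC(C)(C)C#C)ccc12 | intermediate
4 | 7-[(2-methylbut-3-en-2-yl)oxy]-4H-chromen-4-one | O=c1ccoc2cc(OC(C)(C)C=C)ccc12 | intermediate
5 | 7-hydroxy-8-(3-methylbut-2-en-1-yl)-4H-chromen-4-one (7-hydroxy-8-prenylchromone) | O=c1ccoc2c(CC=C(C)C)c(O)ccc12 | intermediate
6 | 8-(3-methylbut-2-en-1-yl)-4-oxo-4H-chromen-7-yl acetate | O=c1ccoc2c(CC=C(C)C)c(OC(C)=O)ccc12 | intermediate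
7 | 4-bromophenol | Oc1ccc(Br)cc1 | starting material
8 | 1-bromo-4-[(2-methylbut-3-yn-2-yl)oxy]benzene | Brc1ccc(OC(C)(C)C#C)cc1 | intermediate
9 | 1-bromo-4-[(2-methylbut-3-en-2-yl)oxy]benzene | Brc1ccc(OC(C)(C)C=C)cc1 | intermediate
10 | {4-[(2-methylbut-3-en-2-yl)oxy]phenyl}lithium (aryllithium) | [Li]c1ccc(OC(C)(C)C=C)cc1 | intermediate
11 | lithium triisopropoxy{4-[(2-methylbut-3-en-2-yl)oxy]phenyl}borate | [Li+].CC(C)O[B-](OC(C)C)(OC(C)C)c1ccc(OC(C)(C)C=C)cc1 | intermediate
12 | {4-[(2-methylbut-3-en-2-yl)oxy]phenyl}boronic acid | OB(O)c1ccc(OC(C)(C)C=C)cc1 | intermediate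
13 | (2S)-2-{4-[(2-methylbut-3-en-2-yl)oxy]phenyl}-8-(3-methylbut-2-en-1-yl)-4-oxo-3,4-dihydro-2H-chromen-7-yl acetate | CC(C)=CCc1c(OC(C)=O)ccc2c1O[C@H](c1ccc(OC(C)(C)C=C)cc1)CC2=O | intermediate
14 | (2S)-2-[4-hydroxy-3-(3-methylbut-2-en-1-yl)phenyl]-8-(3-methylbut-2-en-1-yl)-4-oxo-3,4-dihydro-2H-chromen-7-yl acetate (o-prenylphenol) | CC(C)=CCc1c(OC(C)=O)ccc2c1O[C@H](c1ccc(O)c(CC=C(C)C)c1)CC2=O | intermediate
15 | (2S)-2-(2,2-dimethyl-3,4-dihydro-2H-chromen-6-yl)-8-(3-methylbut-2-en-1-yl)-4-oxo-3,4-dihydro-2H-chromen-7-yl acetate | CC(C)=CCc1c(OC(C)=O)ccc2c1O[C@H](c1ccc3c(c1)CCC(C)(C)O3)CC2=O | intermediate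
16 | Euchrenone a17, (2S)-2-(2,2-dimethyl-3,4-dihydro-2H-chromen-6-yl)-7-hydroxy-8-(3-methylbut-2-en-1-yl)-2,3-dihydro-4H-chromen-4-one | CC(C)=CCc1c(O)ccc2c1O[C@H](c1ccc3c(c1)CCC(C)(C)O3)CC2=O | target

**Step count and risks**
Total steps: 9. Longest linear sequence: 6 steps (steps 1, 2, 3, 7, 8, 9 or steps 4, 5, 6, 7, 8, 9).

Most likely to fail, step 8: once the free 4'-hydroxyl is unveiled at 110 °C, ring C may open and reclose reversibly and erode the configuration at C2. The tertiary allyl ether may also fragment with loss of the C5 unit instead of undergoing the [3,3] shift. In the acidic stage the double bond of the ring A prenyl group may migrate, or the acetyl group may transfer from O7 to O4'. The fallback closes ring D before the fragments are joined; it sets out from 9 and comes back to the route at 15. Bromide 9 is heated in PhNEt2 at 130 °C to give, by Claisen rearrangement, 4-bromo-2-(3-methylbut-2-en-1-yl)phenol F1. Amberlyst 15 in CH2Cl2 at 23 °C cyclises this to 6-bromo-2,2-dimethyl-3,4-dihydro-2H-chromene F2. Treatment with n-BuLi in THF at −78 °C gives (2,2-dimethyl-3,4-dihydro-2H-chromen-6-yl)lithium F3, and B(OiPr)3 converts it into lithium (2,2-dimethyl-3,4-dihydro-2H-chromen-6-yl)triisopropoxyborate F4. Aqueous NH4Cl hydrolyses this to (2,2-dimethyl-3,4-dihydro-2H-chromen-6-yl)boronic acid F5, which is added to chromone 6 under the conditions of step 7 to give 15 directly.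

Second, step 7: facial selectivity may be insufficient or turnover slow with a chromone flanked by the 8-prenyl and 7-acetoxy groups, and the electron-rich boronic acid may protodeboronate competitively. The fallback separates bond formation from stereocontrol; it sets out from 6 and 12 and comes back at 13. The achiral complex [Rh(OH)(cod)]2 alone in PhMe/H2O should give racemic 2-{4-[(2-methylbut-3-en-2-yl)oxy]phenyl}-8-(3-methylbut-2-en-1-yl)-4-oxo-3,4-dihydro-2H-chromen-7-yl acetate F6. Kinetic resolution by Noyori asymmetric transfer hydrogenation with RuCl(p-cymene)[(R,R)-TsDPEN] and HCO2H/Et3N is then expected to reduce the (2R)-ketone to (2R,4R)-4-hydroxy-2-{4-[(2-methylbut-3-en-2-yl)oxy]phenyl}-8-(3-methylbut-2-en-1-yl)-3,4-dihydro-2H-chromen-7-yl acetate F7. The unreacted (2S)-ketone 13 is separated by chromatography.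

Third, step 3: the sigmatropic shift may go to C6 instead of C8, or the tertiary allyl ether may fragment to the phenol and isoprene at 150 °C. The fallback replaces the rearrangement by a cross-coupling; it sets out from 1 and comes back at 6. Iodination of 1 with N-iodosuccinimide in MeCN at the position between the two ring oxygens should give 7-hydroxy-8-iodo-4H-chromen-4-one F8. Ac2O and pyridine convert it into 8-iodo-4-oxo-4H-chromen-7-yl acetate F9. Stille coupling with tributyl(3-methylbut-2-en-1-yl)stannane, Pd(PPh3)4 in DMF at 90 °C then delivers 6.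

**Further compounds**
F1 | step 8 | 4-bromo-2-(3-methylbut-2-en-1-yl)phenol | Oc1ccc(Br)cc1CC=C(C)C
F2 | step 8 | 6-bromo-2,2-dimethyl-3,4-dihydro-2H-chromene | Brc1ccc2OC(C)(C)CCc2c1
F3 | step 8 | (2,2-dimethyl-3,4-dihydro-2H-chromen-6-yl)lithium | [Li]c1ccc2OC(C)(C)CCc2c1
F4 | step 8 | lithium (2,2-dimethyl-3,4-dihydro-2H-chromen-6-yl)triisopropoxyborate | [Li+].CC(C)O[B-](OC(C)C)(OC(C)C)c1ccc2OC(C)(C)CCc2c1
F5 | step 8 | (2,2-dimethyl-3,4-dihydro-2H-chromen-6-yl)boronic acid | OB(O)c1ccc2OC(C)(C)CCc2c1
F6 | step 7 | racemic 2-{4-[(2-methylbut-3-en-2-yl)oxy]phenyl}-8-(3-methylbut-2-en-1-yl)-4-oxo-3,4-dihydro-2H-chromen-7-yl acetate | CC(C)=CCc1c(OC(C)=O)ccc2c1OC(c1ccc(OC(C)(C)C=C)cc1)CC2=O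
F7 | step 7 | (2R,4R)-4-hydroxy-2-{4-[(2-methylbut-3-en-2-yl)oxy]phenyl}-8-(3-methylbut-2-en-1-yl)-3,4-dihydro-2H-chromen-7-yl acetate | CC(C)=CCc1c(OC(C)=O)ccc2c1O[C@@H](c1ccc(OC(C)(C)C=C)cc1)C[C@H]2O
F8 | step 3 | 7-hydroxy-8-iodo-4H-chromen-4-one | O=c1ccoc2c(I)c(O)ccc12
F9 | step 3 | 8-iodo-4-oxo-4H-chromen-7-yl acetate | O=c1ccoc2c(I)c(OC(C)=O)ccc12
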